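In the early times of the north-west run, the reading after 0.167 h put 35% of the substrate charged as substrate, 16% as target and 47% as side product.

| flask | substrate | gas phase | remark | time |
|---|---|---|---|---|
| north-west | 0.034 M | 2.5 mM (held) | run made earlier |  |
| south-east | 0.075 M | 2.5 mM (held) | run made earlier |  |
| flask | 0.050 M | 2.5 mM (held) |  | 5.0 h |

| run | time / h | substrate / % | side product / % | target / % |
|---|---|---|---|---|
| north-west | 0.167 | 35 | 47 | 16 |
| north-west | 0.500 | 13 | 84 | 4 |
| north-west | 0.833 | 4 | 94 | 2 |
| north-west | 1.33 | 3 | 99 | 0 |
| north-west | 2.00 | 0 | 100 | 0 |
| north-west | 2.50 | 0 | 99 | 0 |
| north-west | 3.00 | 0 | 98 | 0 |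
| south-east | 0.417 | 17 | 75 | 5 |
| south-east | 0.833 | 6 | 93 | 2 |
| south-east | 1.33 | 1 | 97 | 0 |
| south-east | 1.50 | 0 | 100 | 0 |
| south-east | 2.00 | 0 | 99 | 0 |
| south-east | 2.50 | 1 | 99 | 0 |
| south-east | 3.00 | 0 | 101 | 0 |

(readings scatter by 1.5 percentage points)

- what was read earlier has a scatter of 1.5 percentage points, one standard deviation
- at the start none of the gas phase is in solution
- the reaction counts as stopped when no species that holds the substrate changes by six tenths of a point or more over the second half of the time

- which holds at 5.0 h: what has brought the reaction to rest, or that it has not come to rest (all of the substrate has reacted / forward and back rates have come level / it is still moving)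
- part of the substrate gone at 5.0 h
- the side product standing at 5.0 h, as a percentage of the substrate charged

My bench rule was the usual one: a first-order decay counts as over after 5 time constants. But that rule counts one store, and these runs showed two. Its border was a ratio. Target over substrate read 0.308 at 0.500 h in the north-west run and 0.294 at 0.417 h in the south-east run. A level ratio reads like two coupled tanks draining together. I saw it level within the scatter, so I counted the pool, substrate plus target.

The north-west pool gave a rate constant k of 3.54 /h. The south-east run, with 2.21 times the charge, gave 3.63 /h. For the flask at 5.0 h that made 17.7 lifetimes. I call this the lifetime count N, the time over the pool's time constant. It is more than the 5 of the bench rule. The pool left by the count was <0.001% of the charge, so I expected the flask at rest with its substrate consumed.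

The forecast said all of the substrate has reacted, with 100% of the substrate gone and 99.5% side product: “the substrate is exhausted”. It took about 4 per hour from the substrate, where I took the pool.

The flask gave all of the substrate has reacted, with 100% gone and 100% side product at 5.0 h.

    gas phase ⇌ dissolved gas, rate k1*(csat - [dissolved gas]) (kL = 0.410 /s)
    substrate + dissolved gas ⇌ target (K = 130 /M, k = 0.680 /M/s)
    substrate → side product (k = 0.00130 /s)
    dissolved gas → decomposed reagent (k = 0.00120 /s)

The flask held 0% target at 5.0 h because of the way back from target to substrate and dissolved gas: the same flask run without that way back ended at 44.6% side product, against 100%. In this flask the side product stood 5 points short at 0.875 h, where N was 3.10 and the count left 4.52%. For the neighbour flask charged with 0.085 M of substrate I counted the same N at 5.0 h, and it gave 100% side product.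

The runs stem from a simulated flask for an exercise; scatter was added.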